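All runs stem from a simulated flask from invented constants.

1. A small charge of solid substrate leaves the reading quickly. In alpha, 0.3% of it is left at 3.00 min, with 60.5% target. In beta, the large charge, 68.2% is left at 3.00 min, with 2.2% target.

| flask | solid substrate | coupling partner | protic impurity | remark | time |
|---|---|---|---|---|---|
| alpha | 0.12 M | 0.32 M | 0.032 M | run made earlier |  |
| beta | 0.69 M | 0.32 M | 0.032 M | run made earlier |  |
| Monday's | 0.60 M | 0.320 M | 0.0320 M |  | 3.0 min |
| Sunday's | 0.50 M | 0.320 M | 0.0320 M |  | 3.0 min |
| Saturday's | 0.30 M | 0.320 M | 0.0320 M |  | 3.0 min |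
| Tuesday's | 0.10 M | 0.320 M | 0.0320 M |  | 3.0 min |
| Thursday's | 0.16 M | 0.320 M | 0.0320 M |  | 3.0 min |

| run | time / min | target / % | solid substrate / % |
|---|---|---|---|
| alpha | 0.250 | 6.5 | 57.7 |
| alpha | 0.833 | 20.1 | 35.3 |
| alpha | 1.33 | 31.8 | 20.5 |
| alpha | 2.00 | 47.4 | 2.9 |
| alpha | 3.00 | 60.5 | 0.3 |
| beta | 0.250 | 0.4 | 92.3 |
| beta | 0.417 | 0.1 | 90.6 |
| beta | 0.833 | 0.2 | 87.2 |
| beta | 1.50 | 0.8 | 81.6 |
| beta | 3.00 | 2.2 | 68.2 |

(standard deviation of a reading: 1 percentage point)

- what was read earlier has a scatter of 1 percentage point, one standard deviation
- at the start none of the solid substrate is in solution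
- what has only dissolved of solid substrate counts as not reacted
- a reading or a percentage of target counts all its forms, free or not

- ranking by amount of target, in percent of the solid substrate charged, from high to low, at 3.0 min (Monday's / Sunday's / Saturday's / Tuesday's / Thursday's)
- the same order at 12 min (Monday's / Sunday's / Saturday's / Tuesday's / Thursday's)
- the amount of target, in percent of the solid substrate charged of the flask you put first, at 3.0 min
- the amount of target, in percent of the solid substrate charged of the flask you put last, at 3.0 min

2. After the first reading, both solid readings fall nearly straight, a zero-order fall. I call its slope r, in M of solid substrate per minute. Alpha gives 0.0376 M/min up to 2.00 min. Beta gives 0.0605 M/min up to 3.00 min. These are two ways to one number, and they part: beta's is 1.61 times alpha's.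

3. Which one cheats? Over those spans, alpha gains 74.6% target per solid lost, but beta only 7.47%. So I read beta's slope as holding a second drain beside the one that gives target. I take alpha's r as the working rate and beta's as the short bound.

4. The forecast ties the sudden early loss to the impurity, and I do too. With S the solid charge and H the impurity charge, Tuesday's needs 1.81 min. I call t = (S − H)/r the clearing time. On beta's rate, Tuesday's needs 1.12 min, so both ways lie below 3.0 min. Thursday's straddles it, at 2.12 min to 3.41 min. Saturday's shortest value is 4.43 min, above it. Clearing times do not order Tuesday's and Thursday's, so I use alpha's target slope over the same span, 0.0280 M/min. At that slope, Thursday's reaches 52.6% at 3.0 min. That is below Tuesday's ceiling (S − H)/S of 68.0%, which the same slope reaches in 2.42 min. So at 3.0 min I put Tuesday's over Thursday's. Behind them I put Saturday's, Sunday's and Monday's, with target falling with charge, as it falls from alpha to beta.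

5. At 12 min, Saturday's ceiling (S − H)/S is 89.3% and Thursday's is 80.0%. But the second drain, rb − r, running over 4.43 min takes an estimated 33.8% of Saturday's charge, leaving 55.5%. I put Thursday's first and Saturday's behind Tuesday's.

6. The forecast gives Tuesday's > Thursday's > Saturday's > Sunday's > Monday's at 3.0 min, with 59% (53% to 66%) and 3.5% (2% to 8%). At 12 min it gives Saturday's > Thursday's > Tuesday's > Sunday's > Monday's, on the ground “the caps rule”. There it differs from me.

7. The flasks give Tuesday's > Thursday's > Saturday's > Sunday's > Monday's at 3.0 min, with 61.2% and 3.84%. At 12 min they give Thursday's > Tuesday's > Saturday's > Sunday's > Monday's: Thursday's holds 63.8% and Saturday's 52.8%.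

    solid substrate ⇌ dissolved substrate, rate k1*(cs1 - [dissolved substrate]) while solid is left; crystals form when [dissolved substrate] > cs1 (solubility = 14.0 mM, k = 0.757 /s)
    dissolved substrate + coupling partner → target (k = 0.142 /M/s)
    solid product ⇌ target, rate k3*(cs3 - [target]) while solid is left; crystals form when [target] > cs3 (solubility = 2.00 mM, k = 0.242 /s)
    solid substrate + protic impurity → quenched substrate (k = 1.53 /M/s)
    solid substrate + target → side product (k = 0.334 /M/s)

Tuesday's clearing time of 1.81 min lies under 3.0 min, and Tuesday's holds 0% solid substrate at 3.00 min; its dissolved target has a half-life of 0.98 min by the step with solid substrate at 0.572 min, shorter than that clearing time. The neighbour of Tuesday's charged with 0.25 M solid substrate has a clearing time of 5.80 min, over 3.0 min, and at 3.00 min it holds 33.9% solid substrate and 25.5% target.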